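## Retrosynthetic overview

1. Target 14 ⇒ acyclic hydroperoxy hydroxy enoate 12. One operation closes the 1,2-dioxane first (6-exo peroxy-Michael, C7a–O bond) and then the γ-lactone (C4a–OH onto the ester).
2. 12 ⇒ dienoate 10 + O2: Co–H hydroperoxidation of the trisubstituted olefin makes the C3–OO bond.
3. 10 ⇒ hydroxy ester 7 + ylide 8 (reduction–olefination); 7 ⇒ ene adduct 6 + alkene 3 (cross-metathesis).
4. 6 ⇒ methyl pyruvate 4 + isobutylene 5 (Cu–bis(oxazoline) carbonyl-ene, sets C4a); 3 ⇒ 1 + 2.
5. Stereocentres (furo[3,2-c][1,2]dioxine numbering of 14): C4a by catalyst, C7a by the cyclisation, C3 formed without control (about 1:1) and its epimer separated at the end.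

Assumption: the Cu(II)–t-Bu-box pyruvate–ene reaction follows the sense of induction I recall for it ((S,S)-ligand gives the (S)-α-hydroxy ester), so the (R,R)-ligand is used to obtain (R)-6.

## Route

Step 1
Reactants: 1 11-bromoundec-1-ene; 2 phenylmagnesium bromide
Product: 3 11-phenylundec-1-ene
Conditions: FeCl3 (5 mol %), TMEDA (1.2 equiv), THF, 0 °C, slow addition of 2
Reagents that add atoms: none
Why: Iron-catalysed Kumada-type coupling of a primary alkyl bromide with an aryl Grignard reagent; the terminal alkene is inert and no stereocentre is formed.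

Step 2
Reactants: 4 methyl pyruvate; 5 isobutylene (2-methylpropene)
Product: 6 methyl (R)-2-hydroxy-2,4-dimethylpent-4-enoate
Conditions: [Cu((R,R)-t-Bu-box)](SbF6)2 (10 mol %), 5 (5 equiv), CH2Cl2, sealed tube, rt
Reagents that add atoms: none
Why: Cu(II)–bis(oxazoline)-catalysed carbonyl-ene reaction in which the pyruvate chelates the square-planar copper centre and isobutylene attacks the open ketone face through a six-membered ene transition state, setting the tertiary carbinol (future C4a) as R (≥95% ee expected).

Step 3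
Reactants: 6 methyl (R)-2-hydroxy-2,4-dimethylpent-4-enoate; 3 11-phenylundec-1-ene
Product: 7 methyl (R)-2-hydroxy-2,4-dimethyl-14-phenyltetradec-4-enoate (E/Z mixture)
Conditions: Hoveyda–Grubbs II (5 mol %), 3 (3 equiv), CH2Cl2, 40 °C
Reagents that add atoms: none
Why: Olefin cross-metathesis of a 1,1-disubstituted alkene with a terminal alkene, driven by loss of ethene; the E/Z ratio does not matter because both isomers give the same tertiary radical in step 5, and the carbinol stereocentre is untouched.

Step 4
Reactants: 7 methyl (R)-2-hydroxy-2,4-dimethyl-14-phenyltetradec-4-enoate (E/Z mixture); 8 methyl (triphenylphosphoranylidene)acetate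
Product: 10 methyl (2E,4R)-4-hydroxy-4,6-dimethyl-16-phenylhexadeca-2,6-dienoate (6E/6Z mixture), via hydroxy aldehyde 9 (not isolated)
Conditions: DIBAL-H (2.2 equiv), CH2Cl2, −78 °C; then 8 (1.5 equiv), −78 °C → rt
Reagents that add atoms: none
Why: One-pot DIBAL-H partial reduction (the aluminium alkoxide chelates and stabilises the hemiacetal) followed by Wittig olefination with a stabilised ylide gives the 2E-enoate; the quaternary carbinol cannot epimerise.

Step 5
Reactants: 10 methyl (2E,4R)-4-hydroxy-4,6-dimethyl-16-phenylhexadeca-2,6-dienoate (6E/6Z mixture)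
Product: 14 (3R,4aR,7aR)-3,4a-dimethyl-3-(10-phenyldecyl)tetrahydro-3H-furo[3,2-c][1,2]dioxin-6(4H)-one (target), via silyl peroxide 11 (not isolated), via hydroperoxide 12 (not isolated), via seco ester 13 (not isolated)
Conditions: Co(thd)2 (5 mol %), O2 (1 atm), Et3SiH (2 equiv), DCE, rt; SiO2 plug; then HCl (cat.), MeOH, 0 °C; then Et2NH, CF3CH2OH, rt; chromatography
Reagents that add atoms: dioxygen, O=O
Why: Isayama–Mukaiyama Co–H hydrogen-atom transfer and O2 capture put the silyl peroxide on the electron-rich trisubstituted olefin (the enoate is left alone), and after desilylation the hydroperoxide adds 6-exo to the enoate (oxa-Michael) through a chair transition state with the C4a methyl equatorial and the C4a hydroxyl axial, which sets C7a as R, cis to the hydroxyl, so that the hydroxy ester lactonises (the hydroperoxide conjugate addition and lactonisation by which these peroxylactones are thought to arise), while C3 forms without control (about 1:1) and its epimer is removed by chromatography.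

## Compound list

1 | 11-bromoundec-1-ene | C=CCCCCCCCCCBr | starting material
2 | phenylmagnesium bromide | Br[Mg]c1ccccc1 | starting material
3 | 11-phenylundec-1-ene | C=CCCCCCCCCCc1ccccc1 | intermediate
4 | methyl pyruvate | CC(=O)C(=O)OC | starting material
5 | isobutylene (2-methylpropene) | CC(C)=C | starting material
6 | methyl (R)-2-hydroxy-2,4-dimethylpent-4-enoate | C=C(C)C[C@@](C(=O)OC)(C)O | intermediate
7 | methyl (R)-2-hydroxy-2,4-dimethyl-14-phenyltetradec-4-enoate (E/Z mixture at C4=C5) | CC(=CCCCCCCCCCc1ccccc1)C[C@@](C(=O)OC)(C)O | intermediate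
8 | methyl (triphenylphosphoranylidene)acetate | COC(=O)C=P(c1ccccc1)(c1ccccc1)c1ccccc1 | starting material
9 | (R)-2-hydroxy-2,4-dimethyl-14-phenyltetradec-4-enal (E/Z mixture, not isolated) | CC(=CCCCCCCCCCc1ccccc1)C[C@@](C=O)(C)O | intermediate
10 | methyl (2E,4R)-4-hydroxy-4,6-dimethyl-16-phenylhexadeca-2,6-dienoate (6E/6Z mixture) | CC(=CCCCCCCCCCc1ccccc1)C[C@@](/C=C/C(=O)OC)(C)O | intermediate
11 | methyl (2E,4R,6R)-4-hydroxy-4,6-dimethyl-16-phenyl-6-[(triethylsilyl)peroxy]hexadec-2-enoate (productive epimer shown; formed with its 6S epimer; not isolated) | C[C@@](OO[Si](CC)(CC)CC)(CCCCCCCCCCc1ccccc1)C[C@@](/C=C/C(=O)OC)(C)O | intermediate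
12 | methyl (2E,4R,6R)-6-hydroperoxy-4-hydroxy-4,6-dimethyl-16-phenylhexadec-2-enoate (not isolated) | C[C@@](OO)(CCCCCCCCCCc1ccccc1)C[C@@](/C=C/C(=O)OC)(C)O | intermediate
13 | methyl 2-[(3R,4R,6R)-4-hydroxy-4,6-dimethyl-6-(10-phenyldecyl)-1,2-dioxan-3-yl]acetate (not isolated) | C[C@@]1(CCCCCCCCCCc2ccccc2)C[C@@](C)(O)[C@@H](CC(=O)OC)OO1 | intermediate
14 | (3R,4aR,7aR)-3,4a-dimethyl-3-(10-phenyldecyl)tetrahydro-3H-furo[3,2-c][1,2]dioxin-6(4H)-one: cis-fused 1,2-dioxane/γ-lactone; Me and 10-phenyldecyl on C3, Me on C4a, H on C7a | C[C@@]1(CCCCCCCCCCc2ccccc2)C[C@@]2(C)OC(=O)C[C@H]2OO1 | target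

## Step count and risks

Total: 5 steps. Longest linear sequence: 4 steps (steps 2–5, from methyl pyruvate).

**Most likely to fail: step 5.** The radical O2 capture gives no control at C3, so at most half of the material is the target. The cobalt hydride may also touch the enoate, and the free hydroperoxide is sensitive. The fallback sets C3 by reagent control instead of radical capture; it sets out from 10 (6E isomer, the major one, separated on AgNO3–silica) and comes back at 14:
- Shi epoxidation (D-fructose-derived ketone, Oxone) gives the (6R,7R)-epoxide F1.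
- Phosphomolybdic acid-catalysed perhydrolysis with ethereal H2O2 opens the epoxide at the tertiary carbon with inversion to the hydroperoxy diol F2.
- Et2NH in CF3CH2OH closes both rings to the side-chain hydroxy peroxylactone F3.
- The extra secondary hydroxyl is removed by Barton–McCombie deoxygenation through the imidazolyl thionocarbamate F4 (thiocarbonyldiimidazole; then Bu3SnH, AIBN, benzene, 80 °C). The β-peroxy radical must be trapped by the stannane before it closes to an epoxide, so the stannane is kept concentrated.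
- This costs three more operations.

**Second: step 3.** The 1,1-disubstituted olefin of 6 sits next to a quaternary carbon and may be slow in cross-metathesis. The fallback carries the chain into the ene reaction; it sets out from 4 and comes back at 7 (and at 11 for the co-formed isomer):
- 2-Methyl-12-phenyldodec-1-ene F5 (from commercial (10-bromodecyl)benzene and isopropenylmagnesium bromide, CuI cat.) replaces isobutylene under the step-2 conditions.
- This gives 7 directly, together with its double-bond isomer, the 4-methylidene hydroxy ester F6.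
- The mixture is taken through the step-4 conditions, where F6 gives the 6-methylidene dienoate F7.
- Both olefin isomers give the same tertiary radical and converge on 11 in step 5.

**Third: step 4.** With a free tertiary hydroxyl next to the ester, the one-pot partial reduction can over-reduce or stall at the aluminium hemiacetal. The fallback reaches the aldehyde by a redox relay; it sets out from 7 and comes back at 10:
- LiAlH4 reduces 7 fully to the diol F8.
- TEMPO/PhI(OAc)2 oxidises only the primary alcohol, and the aldehyde 9 is trapped in the same flask by 8 (tandem oxidation–Wittig).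

## Further compounds

F1 | step 5 | methyl (2E,4R,6R,7R)-6,7-epoxy-4-hydroxy-4,6-dimethyl-16-phenylhexadec-2-enoate | C[C@@]1(O[C@@H]1CCCCCCCCCc1ccccc1)C[C@@](/C=C/C(=O)OC)(C)O
F2 | step 5 | methyl (2E,4R,6S,7R)-6-hydroperoxy-4,7-dihydroxy-4,6-dimethyl-16-phenylhexadec-2-enoate | C[C@@](OO)([C@H](O)CCCCCCCCCc1ccccc1)C[C@@](/C=C/C(=O)OC)(C)O
F3 | step 5 | (3S,4aR,7aR)-3-[(1R)-1-hydroxy-10-phenyldecyl]-3,4a-dimethyltetrahydro-3H-furo[3,2-c][1,2]dioxin-6(4H)-one | C[C@@]1([C@H](O)CCCCCCCCCc2ccccc2)C[C@@]2(C)OC(=O)C[C@H]2OO1
F4 | step 5 | O-{(1R)-1-[(3S,4aR,7aR)-3,4a-dimethyl-6-oxotetrahydro-3H-furo[3,2-c][1,2]dioxin-3-yl]-10-phenyldecyl} 1H-imidazole-1-carbothioate | C[C@@]1([C@H](OC(=S)n2ccnc2)CCCCCCCCCc2ccccc2)C[C@@]2(C)OC(=O)C[C@H]2OO1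
F5 | step 3 | 2-methyl-12-phenyldodec-1-ene | C=C(C)CCCCCCCCCCc1ccccc1
F6 | step 3 | methyl (R)-2-hydroxy-2-methyl-4-methylidene-14-phenyltetradecanoate | C=C(CCCCCCCCCCc1ccccc1)C[C@@](C(=O)OC)(C)O
F7 | step 3 | methyl (2E,4R)-4-hydroxy-4-methyl-6-methylidene-16-phenylhexadec-2-enoate | C=C(CCCCCCCCCCc1ccccc1)C[C@@](/C=C/C(=O)OC)(C)O
F8 | step 4 | (R)-2,4-dimethyl-14-phenyltetradec-4-ene-1,2-diol (E/Z mixture) | CC(=CCCCCCCCCCc1ccccc1)C[C@@](CO)(C)O
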